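## Analysis of the target

The target 19 is a didepside: two benzene rings joined by one aryl ester, with no ring fusion and no stereocentre, so no configuration has to be controlled. Ring A is a benzoic acid (carboxyl on C1) flanked by a heptyl chain on C2 and a methoxy group on C6, and its C4 oxygen carries the acyl group. Ring B is the acyl part: the carbonyl sits on C1 between a free hydroxyl on C2 and a pentyl chain on C6, with a methoxy group on C4. The sensitive site is the central aryl ester, because the ring A aryloxide is a good leaving group and hydroxide, alkoxides, amines and hard carbanions cleave or transacylate it. The free ring A acid is an electron-rich ortho-oxygenated benzoic acid and can decarboxylate under strong acid or heat. The difficulty is regiochemistry and order of events: each ring has three contiguous substituents around a carbonyl carbon, the two oxygens of each ring must be told apart, and two different n-alkyl chains must end up ortho to a carbonyl group. The plan rests on ring B C6, which is ortho to the depside carbonyl and meta to both ring B oxygens. A bromine there is activated for oxidative addition, and the pentyl chain can be delivered as a radical under neutral reducing conditions after the depside has been assembled. The ring B C2 hydroxyl and the ring A carboxyl are carried as benzyl ether and benzyl ester, which one neutral hydrogenolysis removes at the end.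

## Retrosynthetic reasoning

**19 to 18.** The two benzylic C–O bonds are cut last: the ether on ring B C2 and the ester on the ring A carboxyl. A single neutral hydrogenolysis removes both without touching the aryl ester, and because both chains are saturated nothing else in 18 can be reduced.

**18 to 14 and 17.** The bond between ring B C6 and the first carbon of the pentyl chain is cut. This bond is chosen because the chain is the only part of ring B that does not come with a cheap oxygenated arene, and because a bromine at C6 in 14 fixes the site unambiguously. The heptyl chain of ring A is not cut in the same way, since it is already present in 7. The forward reaction must join an aryl carbon to a primary alkyl carbon without a base or a hard carbanion that would attack the depside ester or the benzyl ester. A nickel-catalysed cathodic coupling of the aryl bromide 14 with the redox-active ester 17 meets this demand, because the alkyl group arrives as a radical.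

**17 to 15 and 16.** The N–O acyl bond of 17 is cut. A simple condensation of 15 with 16 gives the radical precursor in one step from bulk chemicals.

**14 to 6 and 12.** The acyl–oxygen bond of the depside is cut, with acid chloride 13 as the activated form of 6. This is the convergent cut: it gives two fragments of similar size, and 12 has only one free hydroxyl, so no site selectivity is needed. The forward reaction has to push a phenol onto a carbonyl shielded by bromine and benzyloxy groups, which calls for the acid chloride and nucleophilic catalysis.

**6 back to 1.** The acid 6 comes from aldehyde 5 by oxidation, 5 from phenol 4 by benzylation, and 4 from 3 by cleavage of the one methyl ether that chelates to the aldehyde. The carbon–carbon bond between ring B C1 and the formyl carbon of 3 is then cut, leading through iminium 2 to 1. In 1 the bromine is meta to both methoxy groups, so electrophilic formylation next to bromine gives the contiguous bromine, carbonyl and oxygen pattern directly.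

**12 back to 7.** The free C4 hydroxyl of 12 is uncovered from allyl ether 11. The C6 methyl ether of 11 is traced to the chelated hydroxyl of 10, and the allyl group of 10 to the more acidic C4 hydroxyl of 9. The benzyl ester 9 comes from acid 8, and the carboxyl carbon of 8 is cut from ring A C1, leading to 7, which already holds the heptyl chain. The sequence uses the built-in difference between the two hydroxyls of a 2,4-dihydroxybenzoate: the free para hydroxyl reacts first, the hydrogen-bonded ortho hydroxyl second.

## Alternatives that were turned down

**Alternative 1:** Ring A is taken apart at two adjacent bonds, C2–heptyl and C1–carboxyl, leading back to the fluoroarene A2.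
- Forward key step: heptyllithium A3 removes the proton between fluorine and methoxy of A2, and fluoride loss gives the aryne A4. A second equivalent of A3 adds at the aryne carbon remote from methoxy, and carboxylation of the aryllithium gives A1.
- For: three contiguous substituents are set in one flask, and the two ring A oxygens are already differentiated as methyl and silyl ethers. On ring A step count this is stronger than the five-step sequence used here.
- Against: A2 has a second acidic position between fluorine and the silyloxy group, and lithiation there leads to the regioisomeric acid. A3 must act as base and as nucleophile in sequence. The aryllithium can add to unreacted A4, and over-addition to the lithium carboxylate gives a ketone. The method also leaves the depside bond and the ring B chain unsolved.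
- Comparison: the chosen route pays with more steps on ring A, but each is routine and the regiochemistry is fixed by the substrate. The one uncertain event is a single late coupling with an independent fallback.

**Alternative 2:** Ring B itself is disconnected at C1–C6, back to the open-chain triketo aryl ester A6 built on phenol 12.
- Forward key step: under mild base the C2 enolate of A6 adds to the C7 ketone in a 6-(enolexo)-exo-trig aldol closure. Dehydration and enolisation then give the resorcylate A5.
- For: ring B, its pentyl chain and the depside link appear together without halogen or metal. A5 emerges with the C2 hydroxyl chelated and the C4 hydroxyl free, so the final methylation is naturally selective and ring B needs no benzyl ether. On protecting-group economy for ring B this is stronger than the chosen route.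
- Against: an aryl ester of a β-keto acid is about the most labile ester there is. The C5 enol oxygen can close onto the ester carbonyl, or C6 can attack it in a Claisen mode, and either path expels the ring A aryloxide and destroys the depside bond. Assembly of A6 requires polyanion or acylketene chemistry, and a methylation in the presence of the depside still follows.
- Comparison: the chosen route keeps both rings aromatic from the start, so there is no competition between folding modes. It accepts a benzyl ether on ring B in exchange.

**Alternative 3:** The depside is cut between the carboxylate oxygen and ring A C4, giving acid A8 and boronate A9.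
- Forward key step: A8 and A9 are joined with Cu(OTf)2 A10 in air to give A7.
- For: the nucleophile is the unhindered carboxylate oxygen, so the shielded acyl carbon never has to be attacked. A9 could come from a sterically controlled C–H borylation of the simple benzoate A11 at its only unflanked position, so the differentiation of the two ring A oxygens disappears. Both points are stronger than in the chosen route.
- Against: O-arylation of carboxylic acids with boronates is much less general than that of amines or phenols, and pinacol boronates transfer slowly to copper. An electron-rich benzoic acid with two ortho substituents is prone to copper-promoted loss of the carboxyl group. Protodeboronation and oxidation of the boronate compete. A8 still needs its own pentyl installation, and the acidic removal of the tert-butyl and methoxymethyl groups threatens the decarboxylation-prone ring A acid.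
- Comparison: the chosen route forms the depside by ordinary acyl chloride chemistry and ends with a neutral hydrogenolysis. Its uncertainty is confined to one carbon–carbon coupling.

Key step: step 12

Assumption: the electrolysis is run in an undivided cell with a sacrificial zinc anode, so zinc ions balance the cathodic reduction.

## Route

**Step 1**
Reactants: 1 1-bromo-3,5-dimethoxybenzene
Product: 3 2-bromo-4,6-dimethoxybenzaldehyde, via aryl iminium chloride 2 (not isolated)
Conditions: POCl3, DMF, 0 → 80 °C; then H2O, 0 °C → rt
Reagents that add atoms: N,N-dimethylformamide (CN(C)C=O); water (O)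
Why: Vilsmeier–Haack formylation; the chloroiminium electrophile attacks the carbon next to bromine, which is para to one methoxy group and ortho to the other, in the usual preference over the doubly ortho position between the methoxy groups, and iminium 2 is hydrolysed on aqueous work-up.

**Step 2**
Reactants: 3 2-bromo-4,6-dimethoxybenzaldehyde
Product: 4 2-bromo-6-hydroxy-4-methoxybenzaldehyde
Conditions: BCl3 (1 M in CH2Cl2), CH2Cl2, −78 → 0 °C; then H2O
Reagents that add atoms: none
Why: Chelation-directed Lewis-acid ether cleavage; BCl3 binds the aldehyde oxygen and the adjacent C6 methoxy oxygen in a six-membered chelate, so only that methyl group leaves as chloromethane while the C4 methyl ether and the bromide stay.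

**Step 3**
Reactants: 4 2-bromo-6-hydroxy-4-methoxybenzaldehyde
Product: 5 2-(benzyloxy)-6-bromo-4-methoxybenzaldehyde
Conditions: BnBr, K2CO3, DMF, rt
Reagents that add atoms: benzyl bromide (BrCc1ccccc1)
Why: Williamson ether synthesis; the acidic salicylaldehyde phenoxide is alkylated by the benzylic halide, and the aldehyde has no α-hydrogen and does not interfere.

**Step 4**
Reactants: 5 2-(benzyloxy)-6-bromo-4-methoxybenzaldehyde
Product: 6 2-(benzyloxy)-6-bromo-4-methoxybenzoic acid
Conditions: NaClO2, NaH2PO4, 2-methyl-2-butene, t-BuOH/THF/H2O, 0 °C → rt
Reagents that add atoms: sodium chlorite ([Na+].[O-]Cl=O)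
Why: Pinnick oxidation; chlorous acid converts the hindered aldehyde into the acid without touching the benzyl ether or the bromide, and the alkene scavenger removes hypochlorous acid before it can chlorinate the electron-rich ring.

**Step 5**
Reactants: 7 5-heptylbenzene-1,3-diol (5-heptylresorcinol)
Product: 8 2-heptyl-4,6-dihydroxybenzoic acid
Conditions: MeOMgOCO2Me (2 M in DMF), 120 °C; then aq. HCl, 0 °C
Reagents that add atoms: methyl magnesium carbonate (COC(=O)O[Mg]OC)
Why: Chelation-controlled ortho-carboxylation of a phenol (a Kolbe–Schmitt-type reaction); the magnesium phenoxide delivers the carboxyl group to the carbon between a hydroxyl and the heptyl chain, as 5-alkylresorcinols are known to do, and cold acid releases the acid from its magnesium salt.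

**Step 6**
Reactants: 8 2-heptyl-4,6-dihydroxybenzoic acid
Product: 9 benzyl 2-heptyl-4,6-dihydroxybenzoate
Conditions: BnBr, KHCO3, DMF, rt
Reagents that add atoms: benzyl bromide (BrCc1ccccc1)
Why: Carboxylate O-alkylation (SN2); hydrogen carbonate deprotonates only the carboxylic acid, so both phenols stay free, and room temperature avoids decarboxylation of the dihydroxybenzoic acid.

**Step 7**
Reactants: 9 benzyl 2-heptyl-4,6-dihydroxybenzoate
Product: 10 benzyl 2-heptyl-6-hydroxy-4-(prop-2-en-1-yloxy)benzoate
Conditions: allyl bromide (1.05 equiv), K2CO3, acetone, rt
Reagents that add atoms: allyl bromide (C=CCBr)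
Why: Selective Williamson etherification; the C4 hydroxyl para to the ester is the more acidic and is unencumbered, whereas the C6 hydroxyl is hydrogen-bonded to the ester carbonyl, so one equivalent of halide reacts at C4.

**Step 8**
Reactants: 10 benzyl 2-heptyl-6-hydroxy-4-(prop-2-en-1-yloxy)benzoate
Product: 11 benzyl 2-heptyl-6-methoxy-4-(prop-2-en-1-yloxy)benzoate
Conditions: MeI, K2CO3, DMF, 50 °C
Reagents that add atoms: iodomethane (CI)
Why: Williamson methylation of the remaining chelated phenol under more forcing conditions; it is the only nucleophilic site left.

**Step 9**
Reactants: 11 benzyl 2-heptyl-6-methoxy-4-(prop-2-en-1-yloxy)benzoate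
Product: 12 benzyl 2-heptyl-4-hydroxy-6-methoxybenzoate
Conditions: Pd(PPh3)4 (cat.), morpholine, THF, rt
Reagents that add atoms: none
Why: Tsuji–Trost deallylation; zerovalent palladium ionises the allyl aryl ether to a π-allyl complex and the phenoxide, morpholine captures the allyl unit, and the benzyl ester and methyl ether are inert.

**Step 10**
Reactants: 6 2-(benzyloxy)-6-bromo-4-methoxybenzoic acid; 12 benzyl 2-heptyl-4-hydroxy-6-methoxybenzoate
Product: 14 benzyl 4-{[2-(benzyloxy)-6-bromo-4-methoxybenzoyl]oxy}-2-heptyl-6-methoxybenzoate, via acid chloride 13 (not isolated)
Conditions: (COCl)2, DMF (cat.), CH2Cl2, 0 °C → rt, concentrate; then 12, Et3N, DMAP, CH2Cl2, 0 °C → rt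
Reagents that add atoms: none
Why: Acid chloride formation followed by DMAP-catalysed O-acylation of a phenol (nucleophilic acyl substitution); 12 has a single unhindered hydroxyl, and the acylpyridinium intermediate overcomes the shielding of the carbonyl by the ortho bromine and benzyloxy groups.

**Step 11**
Reactants: 15 hexanoic acid; 16 N-hydroxyphthalimide
Product: 17 1,3-dioxoisoindolin-2-yl hexanoate
Conditions: DIC, DMAP (cat.), CH2Cl2, rt
Reagents that add atoms: none
Why: Carbodiimide (Steglich-type) condensation of a carboxylic acid with an N-hydroxy imide, giving the redox-active ester.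

**Step 12**
Reactants: 14 benzyl 4-{[2-(benzyloxy)-6-bromo-4-methoxybenzoyl]oxy}-2-heptyl-6-methoxybenzoate; 17 1,3-dioxoisoindolin-2-yl hexanoate
Product: 18 benzyl 4-{[2-(benzyloxy)-4-methoxy-6-pentylbenzoyl]oxy}-2-heptyl-6-methoxybenzoate
Conditions: NiBr2(dme) (10 mol %), 4,4'-di-tert-butyl-2,2'-bipyridine (12 mol %), 17 (1.5 equiv), LiBr, DMA, undivided cell, RVC cathode, Zn anode, constant current, rt
Reagents that add atoms: none
Why: Cathodic reduction turns the bipyridine complex of divalent nickel into a low-valent species that adds oxidatively to the ring B C6–Br bond of 14, which the ortho ester carbonyl activates, giving an arylnickel bromide of divalent nickel. Low-valent nickel or the cathode passes one electron to 17, whose radical anion fragments into phthalimide anion, CO2 and the pentyl radical. The arylnickel species captures this radical to give an aryl alkyl complex of trivalent nickel, reductive elimination forms the C6–pentyl bond, and the monovalent nickel left over is reduced again while the zinc anode dissolves. The closest known reaction type is the nickel-catalysed electroreductive decarboxylative cross-coupling of N-hydroxyphthalimide esters with aryl halides. No ring closes and no stereocentre forms. The site is fixed by the single C–Br bond, and chemoselectivity rests on oxidative addition to C–Br being far faster than insertion into the acyl–oxygen or benzyl–oxygen bonds and on a working potential well short of that needed to reduce aryl benzoates. No base or carbanion is present, so the depside survives; the primary radical cannot rearrange, and the excess of 17 under constant current keeps radical supply in step with oxidative addition, which suppresses hydrodebromination and biaryl formation.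

**Step 13**
Reactants: 18 benzyl 4-{[2-(benzyloxy)-4-methoxy-6-pentylbenzoyl]oxy}-2-heptyl-6-methoxybenzoate
Product: 19 2-heptyl-4-[(2-hydroxy-4-methoxy-6-pentylbenzoyl)oxy]-6-methoxybenzoic acid
Conditions: H2 (1 atm), 10% Pd/C, EtOAc, rt
Reagents that add atoms: none
Why: Catalytic hydrogenolysis of benzylic C–O bonds; the benzyl ether on ring B C2 and the benzyl ester on ring A are both cleaved to toluene under neutral conditions, while the aryl ester, the methyl ethers and the saturated chains are inert.

## Compound list

1 | 1-bromo-3,5-dimethoxybenzene | COc1cc(Br)cc(OC)c1 | starting material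
2 | N-[(2-bromo-4,6-dimethoxyphenyl)methylidene]-N-methylmethanaminium chloride | COc1cc(OC)c(C=[N+](C)C)c(Br)c1.[Cl-] | intermediate (not isolated)
3 | 2-bromo-4,6-dimethoxybenzaldehyde | COc1cc(OC)c(C=O)c(Br)c1 | intermediate
4 | 2-bromo-6-hydroxy-4-methoxybenzaldehyde | COc1cc(O)c(C=O)c(Br)c1 | intermediate
5 | 2-(benzyloxy)-6-bromo-4-methoxybenzaldehyde | COc1cc(OCc2ccccc2)c(C=O)c(Br)c1 | intermediate
6 | 2-(benzyloxy)-6-bromo-4-methoxybenzoic acid | COc1cc(OCc2ccccc2)c(C(=O)O)c(Br)c1 | intermediate
7 | 5-heptylbenzene-1,3-diol | CCCCCCCc1cc(O)cc(O)c1 | starting material
8 | 2-heptyl-4,6-dihydroxybenzoic acid | CCCCCCCc1cc(O)cc(O)c1C(=O)O | intermediate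
9 | benzyl 2-heptyl-4,6-dihydroxybenzoate | CCCCCCCc1cc(O)cc(O)c1C(=O)OCc1ccccc1 | intermediate
10 | benzyl 2-heptyl-6-hydroxy-4-(prop-2-en-1-yloxy)benzoate | CCCCCCCc1cc(OCC=C)cc(O)c1C(=O)OCc1ccccc1 | intermediate
11 | benzyl 2-heptyl-6-methoxy-4-(prop-2-en-1-yloxy)benzoate | CCCCCCCc1cc(OCC=C)cc(OC)c1C(=O)OCc1ccccc1 | intermediate
12 | benzyl 2-heptyl-4-hydroxy-6-methoxybenzoate | CCCCCCCc1cc(O)cc(OC)c1C(=O)OCc1ccccc1 | intermediate
13 | 2-(benzyloxy)-6-bromo-4-methoxybenzoyl chloride | COc1cc(OCc2ccccc2)c(C(=O)Cl)c(Br)c1 | intermediate (not isolated)
14 | benzyl 4-{[2-(benzyloxy)-6-bromo-4-methoxybenzoyl]oxy}-2-heptyl-6-methoxybenzoate | CCCCCCCc1cc(OC(=O)c2c(Br)cc(OC)cc2OCc3ccccc3)cc(OC)c1C(=O)OCc1ccccc1 | intermediate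
15 | hexanoic acid | CCCCCC(=O)O | starting material
16 | N-hydroxyphthalimide | ON1C(=O)c2ccccc2C1=O | starting material
17 | 1,3-dioxoisoindolin-2-yl hexanoate | CCCCCC(=O)ON1C(=O)c2ccccc2C1=O | intermediate
18 | benzyl 4-{[2-(benzyloxy)-4-methoxy-6-pentylbenzoyl]oxy}-2-heptyl-6-methoxybenzoate | CCCCCCCc1cc(OC(=O)c2c(CCCCC)cc(OC)cc2OCc3ccccc3)cc(OC)c1C(=O)OCc1ccccc1 | intermediate
19 | 2-heptyl-4-[(2-hydroxy-4-methoxy-6-pentylbenzoyl)oxy]-6-methoxybenzoic acid | CCCCCCCc1cc(OC(=O)c2c(O)cc(OC)cc2CCCCC)cc(OC)c1C(=O)O | target

## Step count and risks

Total step count: 13. Longest linear sequence: 8 steps (7 → 8 → 9 → 10 → 11 → 12 → 14 → 18 → 19, that is steps 5 to 10, 12 and 13).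

**Step 12 (key step).** The most likely failure is a mismatch of rates. An aryl bromide adds to low-valent nickel more slowly than an iodide, so reduction of 17 can outrun oxidative addition. The alkyl radical is then lost to dimerisation or hydrogen abstraction, and 14 is hydrodebrominated or homocoupled. A lesser risk is attack of the liberated phthalimide anion on the aryl ester. Fallback: a two-electron Negishi coupling in place of the radical manifold. It sets out from 14. Pentylzinc bromide F1, made from 1-bromopentane and zinc dust with LiCl in THF, is coupled with 14 using Pd(OAc)2 and 2-dicyclohexylphosphino-2',6'-dimethoxybiphenyl in THF at room temperature. Alkylzinc halides do not add to esters, and the path returns to the route at 18.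

**Step 10.** Acyl transfer may be slow, because the tetrahedral intermediate at the carbonyl of 13 is crowded by the ortho bromine and benzyloxy groups. Hydrolysis or decomposition of the acid chloride could then win over ester formation. Fallback: change from base-promoted addition–elimination to an acid-promoted acylium pathway. Setting out from 6, trifluoroacetic anhydride in toluene at room temperature gives 2-(benzyloxy)-6-bromo-4-methoxybenzoic trifluoroacetic anhydride F2. This ionises to a linear aroylium ion, stabilised by the C2 and C4 oxygens and no longer shielded by the ortho groups, and capture by 12 returns to the route at 14.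

**Step 5.** Carboxylation could partly go to the carbon between the two hydroxyls, and the product can revert by decarboxylation during acidic work-up or drying. Fallback: carry the carbon as an aldehyde instead. It sets out from 7.
- Vilsmeier–Haack formylation (POCl3, DMF) gives 2-heptyl-4,6-dihydroxybenzaldehyde F3.
- Allyl bromide and K2CO3 in acetone give 2-heptyl-6-hydroxy-4-(prop-2-en-1-yloxy)benzaldehyde F4.
- Iodomethane and K2CO3 in DMF give 2-heptyl-6-methoxy-4-(prop-2-en-1-yloxy)benzaldehyde F5.
- Pinnick oxidation gives 2-heptyl-6-methoxy-4-(prop-2-en-1-yloxy)benzoic acid F6.
- Benzyl bromide and K2CO3 in DMF return to the route at 11.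

**Step 7.** Discrimination between the free and the chelated hydroxyl may be incomplete, giving double allylation, and some C-allylation of the electron-rich ring is possible. Fallback: remove the need for selectivity by tying the carboxyl and the ortho hydroxyl into one ring. It sets out from 8.
- Acetone with trifluoroacetic anhydride and trifluoroacetic acid gives 5-heptyl-7-hydroxy-2,2-dimethyl-4H-1,3-benzodioxin-4-one F7, which has a single free hydroxyl.
- Allyl bromide and K2CO3 give 5-heptyl-2,2-dimethyl-7-(prop-2-en-1-yloxy)-4H-1,3-benzodioxin-4-one F8.
- Benzyl alcohol with NaH in THF opens the dioxinone to the benzyl ester with a free ortho hydroxyl, returning to the route at 10.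

## Further compounds

F1 | step 12 | pentylzinc bromide | CCCCC[Zn]Br
F2 | step 10 | 2-(benzyloxy)-6-bromo-4-methoxybenzoic trifluoroacetic anhydride | COc1cc(OCc2ccccc2)c(C(=O)OC(=O)C(F)(F)F)c(Br)c1
F3 | step 5 | 2-heptyl-4,6-dihydroxybenzaldehyde | CCCCCCCc1cc(O)cc(O)c1C=O
F4 | step 5 | 2-heptyl-6-hydroxy-4-(prop-2-en-1-yloxy)benzaldehyde | CCCCCCCc1cc(OCC=C)cc(O)c1C=O
F5 | step 5 | 2-heptyl-6-methoxy-4-(prop-2-en-1-yloxy)benzaldehyde | CCCCCCCc1cc(OCC=C)cc(OC)c1C=O
F6 | step 5 | 2-heptyl-6-methoxy-4-(prop-2-en-1-yloxy)benzoic acid | CCCCCCCc1cc(OCC=C)cc(OC)c1C(=O)O
F7 | step 7 | 5-heptyl-7-hydroxy-2,2-dimethyl-4H-1,3-benzodioxin-4-one | CCCCCCCc1cc(O)cc2OC(C)(C)OC(=O)c12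
F8 | step 7 | 5-heptyl-2,2-dimethyl-7-(prop-2-en-1-yloxy)-4H-1,3-benzodioxin-4-one | CCCCCCCc1cc(OCC=C)cc2OC(C)(C)OC(=O)c12
A1 | alternative 1 | 2-heptyl-6-methoxy-4-[(triisopropylsilyl)oxy]benzoic acid | CCCCCCCc1cc(O[Si](C(C)C)(C(C)C)C(C)C)cc(OC)c1C(=O)O
A2 | alternative 1 | (3-fluoro-5-methoxyphenoxy)triisopropylsilane | COc1cc(F)cc(O[Si](C(C)C)(C(C)C)C(C)C)c1
A3 | alternative 1 | heptyllithium | [Li]CCCCCCC
A4 | alternative 1 | 3-methoxy-5-[(triisopropylsilyl)oxy]benzyne | COC1=CC(O[Si](C(C)C)(C(C)C)C(C)C)=CC#C1
A5 | alternative 2 | benzyl 4-[(2,4-dihydroxy-6-pentylbenzoyl)oxy]-2-heptyl-6-methoxybenzoate | CCCCCCCc1cc(OC(=O)c2c(O)cc(O)cc2CCCCC)cc(OC)c1C(=O)OCc3ccccc3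
A6 | alternative 2 | benzyl 2-heptyl-6-methoxy-4-[(3,5,7-trioxododecanoyl)oxy]benzoate | CCCCCCCc1cc(OC(=O)CC(=O)CC(=O)CC(=O)CCCCC)cc(OC)c1C(=O)OCc1ccccc1
A7 | alternative 3 | tert-butyl 2-heptyl-6-methoxy-4-{[4-methoxy-2-(methoxymethoxy)-6-pentylbenzoyl]oxy}benzoate | CCCCCCCc1cc(OC(=O)c2c(OCOC)cc(OC)cc2CCCCC)cc(OC)c1C(=O)OC(C)(C)C
A8 | alternative 3 | 4-methoxy-2-(methoxymethoxy)-6-pentylbenzoic acid | CCCCCc1cc(OC)cc(OCOC)c1C(=O)O
A9 | alternative 3 | tert-butyl 2-heptyl-6-methoxy-4-(4,4,5,5-tetramethyl-1,3,2-dioxaborolan-2-yl)benzoate | CCCCCCCc1cc(B2OC(C)(C)C(C)(C)O2)cc(OC)c1C(=O)OC(C)(C)C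
A10 | alternative 3 | Cu(OTf)2, copper bis(trifluoromethanesulfonate) | [Cu+2].[O-]S(=O)(=O)C(F)(F)F.[O-]S(=O)(=O)C(F)(F)F
A11 | alternative 3 | tert-butyl 2-heptyl-6-methoxybenzoate | CCCCCCCc1cccc(OC)c1C(=O)OC(C)(C)C
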